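Watch the level at which target stops in the south flask, the hottest of the four, and do not carry it over unchanged from the theta run.

| setting | beta | theta | south | north-east | north-west | south-west |
|---|---|---|---|---|---|---|
| substrate | 1.5 M | 1.5 M | 1.5 M | 1.5 M | 1.5 M | 1.5 M |
| catalyst | 3.8 mM | 15 mM | 7.5 mM | 7.5 mM | 7.5 mM | 7.5 mM |
| temperature | 10 °C | 45 °C | 75 °C | 35 °C | 55 °C | 15 °C |
| remark | run made earlier | run made earlier |  |  |  |  |
| time |  |  | 6.0 h | 6.0 h | 6.0 h | 6.0 h |

- beta (time / h: target / %, substrate / %): 6.00: 0, 84.2; 15.0: 2.2, 68.1; 30.0: 1.4, 47.9; 50.0: 3.9, 33.9; 72.0: 6.8, 22.0; 96.0: 14.6, 15.6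
- theta (time / h: target / %, substrate / %): 3.00: 58.5, 0.3; 6.00: 79.0, 0; 8.00: 84.7, 0; 12.0: 87.6, 1.1; 20.0: 87.0, 0

(scatter of a reading: 1 percentage point)

- which flask leads in amount of target, in percent of the substrate charged ("all alike" within 1.5 percentage points) (south / north-east / north-west / south-west / all alike)
- how much target is there at the end, in percent of the substrate charged: south
- how much target is there at the end, in percent of the substrate charged: north-east
- how much target is there at the end, in percent of the substrate charged: north-west
- how much target is there at the end, in percent of the substrate charged: south-west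

- a reading or a percentage of target counts all its forms, free or not

In the beta run, target reads 0% at 6.00 h while substrate is down to 84.2%, so substrate passes through an intermediate first. The logarithmic fall of substrate in that run is 0.0245 h⁻¹ up to 30.0 h, at a mean level of 70.8%. After that it is 0.0170 h⁻¹, at a mean level of 28.8%. A rate that drifts down with c(substrate) suggests a one-substrate route beside a route pairing two substrate.

A straight line through these two points gives a ratio S of 0.659 for beta. The route's share of the substrate, and so the level of target, is then S·ln(1+1/S). The theta level of 87.3% returns S = 3.27. Assume that catalyst acts after the branch and that ln S runs straight against reciprocal absolute temperature. South then gets 9.99. Carry this branch ratio, the rate of the one-substrate route over the rate of pairing at the start of the flask, a selectivity factor. It puts the south level at 95.3%.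

Now draw the south curve. It starts flat, as in beta. Theta approaches its level at 0.415 h⁻¹. The end of beta, counting all lost substrate as intermediate, gives 0.00466 h⁻¹. Taking this rise as proportional to catalyst, south rises at 1.82 h⁻¹. The knee therefore comes near 0.381 h, and the curve lies flat well before 6.0 h. This reckoning expects south to lead.

The forecast also names south, with south at 86% (70% to 91%), north-east 28%, north-west 82% and south-west 1.3%. It reads theta as rising “to a stable plateau near 87.5%”, and its south figure is lower than this reckoning.

The flasks give south the lead: south 94.9%, north-east 26.9%, north-west 86.4%, south-west 0.653%.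

    substrate → intermediate (k = 0.00660 min⁻¹, Ea = 103 kJ mol⁻¹)
    catalyst + intermediate → catalyst + target (k = 0.240 M⁻¹ min⁻¹, Ea = 68.0 kJ mol⁻¹)
    crystals ⇌ target, rate k3*(cs3 - [target]) while solid is left; crystals form when [target] > cs3 (solubility = 0.650 M, k = 0.0130 min⁻¹)
    2 substrate → self-condensation product (k = 0.00110 M⁻¹ min⁻¹, Ea = 69.0 kJ mol⁻¹)
    (constants at 35 °C)

In south, half of the turnover of substrate into intermediate was done by 1.00 min, and 73% of the turnover of intermediate into target by 0.600 h. Crystals then went on growing, from 42.2% at 3.00 h to 50.7% at 6.00 h, all counted in target. The ratio 9.99 leaves 4.70% for pairing, and south holds 5.08% of self-condensation product. At one temperature the ratio falls as c(substrate) rises, so the neighbour of south charged with 2.5 M gets 5.99 and a level of 92.5%, and that flask stands at 91.9%.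

All runs were generated by integration from invented constants, and the scatter is random.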